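**Plan**

- Retrosynthesis: the C5=C6 enol-lactone alkene and the C12 carbonyl are taken back to a furan (C6, C7, C11, C12 and the ring oxygen). The C8 ester is taken back to a C8 ketone, and the C9–C10 bond is cut as an aldol bond. This opens the ten-membered ring to a cis-2,5-disubstituted oxolane with an acetyl group on C1 and a furylmethyl group on C4, the furan carrying a bromoacetyl group on C7.
- Forward order of rings: oxolane (epoxide opening, step 2), furan (Feist–Benary annulation on the C5–C6 arm, step 5), ten-membered carbocycle by C9–C10 closure (step 10), butenolide by singlet-oxygen unmasking of the furan and dehydration (steps 13 and 14).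
- Enabling feature: C1 and C4 are cis on the oxolane and C6 and C7 are adjacent on the planar furan, so C9 and the C10 carbonyl are held within reach and only a nine-membered ring (counted through the oxolane oxygen) has to close. The oxolane oxygen on C1 is α to the C10 carbonyl and allows chelation.
- The furan is a ring that is not in the target: it fixes C6 and C7 during ring closure and defers the C5=C6 alkene until the macrocycle can dictate its geometry.
- Stereochemistry: C4 from (R)-linalool; C1 from reagent-controlled Shi epoxidation and invertive 5-exo opening; C10 in the key step by chelation; C8 by chelation-controlled syn reduction; C5=C6 geometry by the ring.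

Key step: step 10

Remark on locants: germacrane numbering is used (C1 oxolane CH, C4 oxolane quaternary carbon, C5=C6 ylidene, C7, C8 ester carbinol, C9 methylene, C10 tertiary carbinol, C11, C12 lactone carbonyl, C13 CH2OAc, C14 methyl on C10, C15 methyl on C4).
Remark on the chemistry: commercial (R)-(−)-linalool is taken as enantiomerically pure; any minor enantiomer would become a diastereomer in step 2 and be removed there.

**Step 1**
Reactants: 1 (3R)-3,7-dimethylocta-1,6-dien-3-ol ((R)-linalool)
Product: 2 (3R)-3,7-dimethyloct-6-ene-1,3-diol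
Conditions: 9-borabicyclo[3.3.1]nonane (2.3 equiv), THF, 0 °C to rt; then NaOH, H2O2, H2O, 0 °C to rt
Reagents that add atoms: hydrogen peroxide, OO
Why: Anti-Markovnikov hydroboration–oxidation; the hindered borane should add only to the monosubstituted vinyl group and leave the trisubstituted alkene, and the C4 carbinol centre of 1 is not touched.

**Step 2**
Reactants: 2 (3R)-3,7-dimethyloct-6-ene-1,3-diol
Product: 4 2-[(2S,5R)-5-(2-hydroxyethyl)-5-methyloxolan-2-yl]propan-2-ol, via epoxide 3 (not isolated)
Conditions: 1,2:4,5-di-O-isopropylidene-β-D-erythro-hexo-2,3-diulo-2,6-pyranose (Shi ketone from D-fructose, 0.3 equiv), KHSO5 (as 2KHSO5·KHSO4·K2SO4), K2CO3, Bu4NHSO4, MeCN/CH2(OMe)2/aq. Na2B4O7 buffer, 0 °C; then (1S)-(+)-10-camphorsulfonic acid (0.1 equiv), CH2Cl2, 0 °C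
Reagents that add atoms: potassium peroxymonosulfate, [K+].[O-]S(=O)(=O)OO
Why: Shi asymmetric epoxidation (chiral dioxirane, spiro transition state) should give the R epoxide 3 at the trisubstituted alkene, and acid-catalysed 5-exo-tet opening by the tertiary hydroxyl inverts that carbon to set C1 as S, cis to the hydroxyethyl arm; a minor oxane isomer from 6-endo attack is expected and is to be separated.

**Step 3**
Reactants: 4 2-[(2S,5R)-5-(2-hydroxyethyl)-5-methyloxolan-2-yl]propan-2-ol
Product: 5 2-[(2R,5S)-5-(2-hydroxypropan-2-yl)-2-methyloxolan-2-yl]acetaldehyde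
Conditions: 2,2,6,6-tetramethylpiperidin-1-oxyl (0.1 equiv), PhI(OAc)2 (1.2 equiv), CH2Cl2, rt
Reagents that add atoms: none
Why: Oxoammonium-mediated oxidation (nitroxyl radical with PhI(OAc)2) is selective for the primary alcohol and stops at the aldehyde; the tertiary alcohol cannot be oxidised.

**Step 4**
Reactants: 5 2-[(2R,5S)-5-(2-hydroxypropan-2-yl)-2-methyloxolan-2-yl]acetaldehyde; 6 tert-butyl diazoacetate
Product: 7 tert-butyl 4-[(2R,5S)-5-(2-hydroxypropan-2-yl)-2-methyloxolan-2-yl]-3-oxobutanoate
Conditions: SnCl2 (0.1 equiv), CH2Cl2, rt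
Reagents that add atoms: none
Why: Roskamp homologation; Lewis-acid-catalysed addition of the diazo ester to the aldehyde, 1,2-hydride shift and loss of N2 should give the β-keto ester without base, which spares the β-alkoxy aldehyde from elimination.

**Step 5**
Reactants: 7 tert-butyl 4-[(2R,5S)-5-(2-hydroxypropan-2-yl)-2-methyloxolan-2-yl]-3-oxobutanoate; 8 3-chloro-2-oxopropyl acetate
Product: 10 tert-butyl 4-(acetoxymethyl)-2-{[(2R,5S)-5-(2-hydroxypropan-2-yl)-2-methyloxolan-2-yl]methyl}furan-3-carboxylate, via dihydrofuranol 9 (not isolated)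
Conditions: pyridine, 50 °C; then p-toluenesulfonic acid monohydrate (0.1 equiv), CH2Cl2, rt
Reagents that add atoms: none
Why: Feist–Benary furan synthesis; aldol addition of C7 to the ketone of 8, 5-exo-tet O-alkylation by the C6 enol oxygen with loss of chloride, then acid-catalysed dehydration of 9 should give the furan with CH2OAc on C11 and hydrogen on C12.

**Step 6**
Reactants: 10 tert-butyl 4-(acetoxymethyl)-2-{[(2R,5S)-5-(2-hydroxypropan-2-yl)-2-methyloxolan-2-yl]methyl}furan-3-carboxylate
Product: 12 tert-butyl 4-(acetoxymethyl)-2-{[(2R,5S)-2-methyl-5-(prop-1-en-2-yl)oxolan-2-yl]methyl}furan-3-carboxylate, via chlorosulfite 11 (not isolated)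
Conditions: SOCl2 (1.5 equiv), pyridine (6 equiv), CH2Cl2, −30 to 0 °C
Reagents that add atoms: none
Why: Dehydration through the chlorosulfite; E2 removal of one of the six methyl hydrogens by pyridine is expected to win over abstraction of the single hindered ring hydrogen on the oxygen-bearing C1, giving the isopropenyl group and leaving C1 intact.

**Step 7**
Reactants: 12 tert-butyl 4-(acetoxymethyl)-2-{[(2R,5S)-2-methyl-5-(prop-1-en-2-yl)oxolan-2-yl]methyl}furan-3-carboxylate
Product: 14 tert-butyl 2-{[(2R,5S)-5-acetyl-2-methyloxolan-2-yl]methyl}-4-(acetoxymethyl)furan-3-carboxylate, via diol 13 (not isolated)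
Conditions: K2OsO4·2H2O (0.02 equiv), NaIO4 (4 equiv), 2,6-lutidine (2 equiv), 1,4-dioxane/H2O (3:1), rt
Reagents that add atoms: sodium periodate, [Na+].[O-]I(=O)(=O)=O; water, O
Why: Lemieux–Johnson cleavage; the 1,1-disubstituted alkene should be dihydroxylated faster than the ester-deactivated furan and diol 13 is cleaved by periodate to the C10 methyl ketone, the near-neutral medium protecting the α-centre C1 from epimerisation.

**Step 8**
Reactants: 14 tert-butyl 2-{[(2R,5S)-5-acetyl-2-methyloxolan-2-yl]methyl}-4-(acetoxymethyl)furan-3-carboxylate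
Product: 15 2-{[(2R,5S)-5-acetyl-2-methyloxolan-2-yl]methyl}-4-(acetoxymethyl)furan-3-carboxylic acid
Conditions: CF3CO2H/CH2Cl2 (1:4), 0 °C
Reagents that add atoms: none
Why: Acidolysis of the tert-butyl ester (E1 loss of 2-methylpropene) should free the acid, while the primary acetate, the carboxyl-deactivated furan and the α-alkoxy ketone are expected to survive at 0 °C.

**Step 9**
Reactants: 15 2-{[(2R,5S)-5-acetyl-2-methyloxolan-2-yl]methyl}-4-(acetoxymethyl)furan-3-carboxylic acid
Product: 18 [5-{[(2R,5S)-5-acetyl-2-methyloxolan-2-yl]methyl}-4-(bromoacetyl)furan-3-yl]methyl acetate, via acid chloride 16 (not isolated), via diazoketone 17 (not isolated)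
Conditions: (COCl)2 (1.5 equiv), N,N-dimethylformamide (0.05 equiv), CH2Cl2, 0 °C to rt; evaporate; CH2N2 (3 equiv), Et2O/THF, 0 °C; then 48% aq. HBr, 0 °C
Reagents that add atoms: diazomethane, C=[N+]=[N-]; hydrogen bromide, Br
Why: Nierenstein-type sequence; acid chloride 16 is acylated on carbon by diazomethane to diazoketone 17 (a second equivalent takes up HCl), and HBr protonates the diazo carbon and displaces N2, which places the bromine, and so the later enolate, at C9 only.

**Step 10**
Reactants: 18 [5-{[(2R,5S)-5-acetyl-2-methyloxolan-2-yl]methyl}-4-(bromoacetyl)furan-3-yl]methyl acetate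
Product: 20 (1S,4R,10R)-13-acetoxy-10-hydroxy-1,4:6,12-diepoxygermacra-6,11-dien-8-one, via samarium enolate 19 (not isolated)
Conditions: SmI2 (2.5 equiv), THF, −78 °C, 18 added over 6 h (final 0.002 M); then −40 °C; pH 7 phosphate buffer
Reagents that add atoms: none
Why: Two single-electron transfers from divalent samarium cleave the C9–Br bond and give the trivalent samarium enolate 19 of the C8 ketone with the nucleophilic carbon fixed at C9, and this enolate adds to the C10 methyl ketone, which is an α-alkoxy ketone because C1 carries the oxolane oxygen. The closest known reaction type is the SmI2-mediated intramolecular Reformatsky (aldol) reaction of α-halo carbonyl compounds, which is used to close eight- to eleven-membered rings. The ring formed is the ten-membered carbocycle C1–C10 (nine-membered when counted through the oxolane oxygen), closed in a 10-(enolendo)-exo-trig mode; the cis-2,5-disubstituted oxolane (C1, C4) and the ortho-disubstituted furan (C6, C7) leave only the C4–C5, C5–C6, C7–C8 and C8–C9 bonds free to rotate, so the two termini are held close. The new C10 stereocentre is set by chelation: trivalent samarium bridges the enolate oxygen, the C10 carbonyl oxygen and the oxolane oxygen, which turns the carbonyl syn to the C1–O bond, and the tether from C4 can then reach only the carbonyl face turned toward C4, which gives 10R. The step needs chemoselective reduction of the C–Br bond beside the ketone and the acetate (α-bromo ketones are reduced far faster at −78 °C without additives), an enolate that does not equilibrate to C14 or C1 (non-basic conditions, so C1 is not epimerised) and ring closure in preference to intermolecular aldol addition (slow addition, high dilution). A cold neutral quench should prevent retro-aldol opening of the medium-ring β-hydroxy ketone.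

**Step 11**
Reactants: 20 (1S,4R,10R)-13-acetoxy-10-hydroxy-1,4:6,12-diepoxygermacra-6,11-dien-8-one
Product: 22 (1S,4R,8S,10R)-13-acetoxy-1,4:6,12-diepoxygermacra-6,11-diene-8,10-diol, via diethylborinate 21 (not isolated)
Conditions: Et2BOMe (1.2 equiv), THF/MeOH (4:1), −78 °C; NaBH4 (1.5 equiv), −78 °C; AcOH, then MeOH co-evaporation
Reagents that add atoms: none
Why: Narasaka–Prasad reduction; the boron of borinate 21 chelates the C8 carbonyl, the ring bond to C1 should sit pseudo-equatorial on the chelate and external axial hydride delivery then gives the 1,3-syn diol, that is 8S, while the acetate is inert at −78 °C.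

**Step 12**
Reactants: 22 (1S,4R,8S,10R)-13-acetoxy-1,4:6,12-diepoxygermacra-6,11-diene-8,10-diol
Product: 23 (1S,4R,8S,10R)-13-acetoxy-10-hydroxy-8-(methacryloyloxy)-1,4:6,12-diepoxygermacra-6,11-diene
Conditions: methacrylic anhydride (1.5 equiv), Et3N (3 equiv), 4-(dimethylamino)pyridine (0.2 equiv), CH2Cl2, 0 °C to rt
Reagents that add atoms: methacrylic anhydride, C=C(C)C(=O)OC(=O)C(C)=C
Why: Acylation under nucleophilic catalysis should esterify the secondary C8 alcohol only, the tertiary C10 alcohol being too hindered to react under these conditions.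

**Step 13**
Reactants: 23 (1S,4R,8S,10R)-13-acetoxy-10-hydroxy-8-(methacryloyloxy)-1,4:6,12-diepoxygermacra-6,11-diene
Product: 25 (1S,4R,8S,10R)-13-acetoxy-6,10-dihydroxy-8-(methacryloyloxy)-1,4-epoxygermacr-7(11)-en-12,6-olide (C6 epimers), via endoperoxide 24 (not isolated)
Conditions: O2, 5,10,15,20-tetraphenylporphyrin (0.01 equiv), visible light, CH2Cl2, −78 °C; then i-Pr2NEt (2 equiv), −78 °C to rt
Reagents that add atoms: oxygen, O=O
Why: [4+2] cycloaddition of singlet oxygen across C6 and C12 of the furan gives endoperoxide 24, and base-induced Kornblum–DeLaMare fragmentation at C12–H, the only hydrogen on a peroxide carbon, should put the carbonyl at C12 and the hydroxyl at C6; the electron-poor methacrylate does not react with singlet oxygen.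

**Step 14**
Reactants: 25 (1S,4R,8S,10R)-13-acetoxy-6,10-dihydroxy-8-(methacryloyloxy)-1,4-epoxygermacr-7(11)-en-12,6-olide
Product: 27 (1S,4R,5E,8S,10R)-13-acetoxy-10-hydroxy-8-(methacryloyloxy)-1,4-epoxygermacra-5,7(11)-dien-12,6-olide (CNP0516045.1), via mesylate 26 (not isolated)
Conditions: MeSO2Cl (1.5 equiv), Et3N (4 equiv), CH2Cl2, −40 to 0 °C
Reagents that add atoms: none
Why: Sulfonylation of the acidic lactol hydroxyl at C6 and loss of methanesulfonate with removal of a C5 hydrogen, the only β-hydrogen, is a known dehydration of γ-hydroxybutenolides to γ-ylidene butenolides; the bridged ring should allow only the ring-cis C5=C6 geometry, which is the E descriptor of the target.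

**Compound list**

1 | (3R)-3,7-dimethylocta-1,6-dien-3-ol, (R)-linalool | CC(C)=CCC[C@](C)(C=C)O | starting material
2 | (3R)-3,7-dimethyloct-6-ene-1,3-diol | CC(C)=CCC[C@](C)(CCO)O | intermediate
3 | (3R)-5-[(2R)-3,3-dimethyloxiran-2-yl]-3-methylpentane-1,3-diol (epoxide, not isolated) | CC1(C)O[C@@H]1CC[C@](C)(CCO)O | intermediate
4 | 2-[(2S,5R)-5-(2-hydroxyethyl)-5-methyloxolan-2-yl]propan-2-ol | CC(C)(O)[C@@H]1CC[C@](C)(CCO)O1 | intermediate
5 | 2-[(2R,5S)-5-(2-hydroxypropan-2-yl)-2-methyloxolan-2-yl]acetaldehyde | CC(C)(O)[C@@H]1CC[C@](C)(CC=O)O1 | intermediate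
6 | tert-butyl diazoacetate | CC(C)(C)OC(=O)C=[N+]=[N-] | starting material
7 | tert-butyl 4-[(2R,5S)-5-(2-hydroxypropan-2-yl)-2-methyloxolan-2-yl]-3-oxobutanoate | CC(C)(O)[C@@H]1CC[C@](C)(CC(=O)CC(=O)OC(C)(C)C)O1 | intermediate
8 | 3-chloro-2-oxopropyl acetate | CC(=O)OCC(=O)CCl | starting material
9 | tert-butyl 4-(acetoxymethyl)-4-hydroxy-2-{[(2R,5S)-5-(2-hydroxypropan-2-yl)-2-methyloxolan-2-yl]methyl}-4,5-dihydrofuran-3-carboxylate (dihydrofuranol, not isolated) | CC(C)(O)[C@@H]1CC[C@](C)(CC2=C(C(=O)OC(C)(C)C)C(O)(COC(C)=O)CO2)O1 | intermediate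
10 | tert-butyl 4-(acetoxymethyl)-2-{[(2R,5S)-5-(2-hydroxypropan-2-yl)-2-methyloxolan-2-yl]methyl}furan-3-carboxylate | CC(C)(O)[C@@H]1CC[C@](C)(Cc2occ(COC(C)=O)c2C(=O)OC(C)(C)C)O1 | intermediate
11 | chlorosulfite ester of the tertiary alcohol of 10 (not isolated) | CC(C)(OS(=O)Cl)[C@@H]1CC[C@](C)(Cc2occ(COC(C)=O)c2C(=O)OC(C)(C)C)O1 | intermediate
12 | tert-butyl 4-(acetoxymethyl)-2-{[(2R,5S)-2-methyl-5-(prop-1-en-2-yl)oxolan-2-yl]methyl}furan-3-carboxylate | C=C(C)[C@@H]1CC[C@](C)(Cc2occ(COC(C)=O)c2C(=O)OC(C)(C)C)O1 | intermediate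
13 | tert-butyl 4-(acetoxymethyl)-2-{[(2R,5S)-5-(1,2-dihydroxypropan-2-yl)-2-methyloxolan-2-yl]methyl}furan-3-carboxylate (diol, not isolated) | CC(O)(CO)[C@@H]1CC[C@](C)(Cc2occ(COC(C)=O)c2C(=O)OC(C)(C)C)O1 | intermediate
14 | tert-butyl 2-{[(2R,5S)-5-acetyl-2-methyloxolan-2-yl]methyl}-4-(acetoxymethyl)furan-3-carboxylate | CC(=O)[C@@H]1CC[C@](C)(Cc2occ(COC(C)=O)c2C(=O)OC(C)(C)C)O1 | intermediate
15 | 2-{[(2R,5S)-5-acetyl-2-methyloxolan-2-yl]methyl}-4-(acetoxymethyl)furan-3-carboxylic acid | CC(=O)[C@@H]1CC[C@](C)(Cc2occ(COC(C)=O)c2C(=O)O)O1 | intermediate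
16 | acid chloride of 15 (not isolated) | CC(=O)[C@@H]1CC[C@](C)(Cc2occ(COC(C)=O)c2C(=O)Cl)O1 | intermediate
17 | [5-{[(2R,5S)-5-acetyl-2-methyloxolan-2-yl]methyl}-4-(diazoacetyl)furan-3-yl]methyl acetate (diazoketone, not isolated) | CC(=O)[C@@H]1CC[C@](C)(Cc2occ(COC(C)=O)c2C(=O)C=[N+]=[N-])O1 | intermediate
18 | [5-{[(2R,5S)-5-acetyl-2-methyloxolan-2-yl]methyl}-4-(bromoacetyl)furan-3-yl]methyl acetate | CC(=O)[C@@H]1CC[C@](C)(Cc2occ(COC(C)=O)c2C(=O)CBr)O1 | intermediate
19 | diiodosamarium enolate of the C8 ketone of 18, C8(OSmI2)=C9H2 (not isolated) | CC(=O)[C@@H]1CC[C@](C)(Cc2occ(COC(C)=O)c2C(=C)O[Sm](I)I)O1 | intermediate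
20 | (1S,4R,10R)-13-acetoxy-10-hydroxy-1,4:6,12-diepoxygermacra-6,11-dien-8-one (furan on C6, C7, C11, C12; oxolane bridge C1–O–C4) | O=C1C[C@@](C)(O)[C@@H]2CC[C@](C)(Cc3occ(COC(C)=O)c31)O2 | intermediate
21 | 10-O-diethylborinate of 20 (not isolated) | O=C1C[C@@](C)(OB(CC)CC)[C@@H]2CC[C@](C)(Cc3occ(COC(C)=O)c31)O2 | intermediate
22 | (1S,4R,8S,10R)-13-acetoxy-1,4:6,12-diepoxygermacra-6,11-diene-8,10-diol | O[C@H]1C[C@@](C)(O)[C@@H]2CC[C@](C)(Cc3occ(COC(C)=O)c31)O2 | intermediate
23 | (1S,4R,8S,10R)-13-acetoxy-10-hydroxy-8-(methacryloyloxy)-1,4:6,12-diepoxygermacra-6,11-diene | C=C(C)C(=O)O[C@H]1C[C@@](C)(O)[C@@H]2CC[C@](C)(Cc3occ(COC(C)=O)c31)O2 | intermediate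
24 | 6,12-endoperoxide of the furan of 23 (not isolated) | C=C(C)C(=O)O[C@H]1C[C@@](C)(O)[C@@H]2CC[C@](C)(CC34OOC(O3)C(COC(C)=O)=C41)O2 | intermediate
25 | (1S,4R,8S,10R)-13-acetoxy-6,10-dihydroxy-8-(methacryloyloxy)-1,4-epoxygermacr-7(11)-en-12,6-olide (C6 epimers) | C=C(C)C(=O)O[C@H]1C[C@@](C)(O)[C@@H]2CC[C@](C)(CC3(O)OC(=O)C(COC(C)=O)=C31)O2 | intermediate
26 | 6-O-methanesulfonate of 25 (not isolated) | C=C(C)C(=O)O[C@H]1C[C@@](C)(O)[C@@H]2CC[C@](C)(CC3(OS(C)(=O)=O)OC(=O)C(COC(C)=O)=C31)O2 | intermediate
27 | (1S,4R,5E,8S,10R)-13-acetoxy-10-hydroxy-8-(methacryloyloxy)-1,4-epoxygermacra-5,7(11)-dien-12,6-olide, CNP0516045.1 | C=C(C)C(=O)O[C@H]1C[C@@](C)(O)[C@@H]2CC[C@](C)(/C=C3/OC(=O)C(COC(C)=O)=C31)O2 | target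

**Totals**

Total step count: 14. Longest linear sequence: 14 steps (fully linear from 1).

**Steps most likely to fail**

1. Step 10 (key ring closure). Intermolecular aldol addition, protonation of the enolate or retro-aldol opening may outrun closure of the ten-membered ring. Fallback: set out from 18 and separate enolate formation from ring closure. Reductive silylation (Zn, Me3SiCl, THF) should give the trimethylsilyl enol ether of the C8 ketone F1. This is cyclised by a chelation-controlled Mukaiyama aldol reaction (MgBr2·OEt2, CH2Cl2, high dilution, −78 °C), in which magnesium holds the C10 carbonyl syn to the oxolane oxygen. The 10-O-trimethylsilyl ether of the aldol F2 is cleaved on aqueous work-up, and the route is rejoined at 20.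

2. Step 11 (C8 reduction). Poor facial selectivity may arise because the methyl group on the quaternary C10 must sit axial on the boron chelate, and the 8R alcohol could then predominate. Fallback: set out from 20 and use intramolecular hydride delivery (Evans–Saksena reduction, Me4NBH(OAc)3, AcOH/MeCN, −20 °C) to make the 1,3-anti diol, the 8R epimer of the diol F3, on purpose. Mitsunobu esterification with methacrylic acid (PPh3, diisopropyl azodicarboxylate, THF) then inverts C8 and returns to the route at 23.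

3. Step 14 (dehydration). The free tertiary C10 hydroxyl may be sulfonylated and eliminated, or may capture the C6 cation across the ring as a ketal. Fallback: set out from 23 and mask the hydroxyl first. 1-(Trimethylsilyl)imidazole should give the 10-O-trimethylsilyl ether of the furan F4. Photooxygenation gives the endoperoxide F5, and i-Pr2NEt converts it to the silylated hydroxybutenolide F6. MeSO2Cl/Et3N gives, through the mesylate F7, the silylated ylidene butenolide F8. HF·pyridine (THF, 0 °C) removes the silyl ether and comes back to the route at 27.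

**Further compounds**

F1 | step 10 | [5-{[(2R,5S)-5-acetyl-2-methyloxolan-2-yl]methyl}-4-{1-[(trimethylsilyl)oxy]ethenyl}furan-3-yl]methyl acetate | CC(=O)[C@@H]1CC[C@](C)(Cc2occ(COC(C)=O)c2C(=C)O[Si](C)(C)C)O1
F2 | step 10 | 10-O-trimethylsilyl ether of 20 | O=C1C[C@@](C)(O[Si](C)(C)C)[C@@H]2CC[C@](C)(Cc3occ(COC(C)=O)c31)O2
F3 | step 11 | (1S,4R,8R,10R)-13-acetoxy-1,4:6,12-diepoxygermacra-6,11-diene-8,10-diol | O[C@@H]1C[C@@](C)(O)[C@@H]2CC[C@](C)(Cc3occ(COC(C)=O)c31)O2
F4 | step 14 | 10-O-trimethylsilyl ether of 23 | C=C(C)C(=O)O[C@H]1C[C@@](C)(O[Si](C)(C)C)[C@@H]2CC[C@](C)(Cc3occ(COC(C)=O)c31)O2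
F5 | step 14 | 6,12-endoperoxide of F4 | C=C(C)C(=O)O[C@H]1C[C@@](C)(O[Si](C)(C)C)[C@@H]2CC[C@](C)(CC34OOC(O3)C(COC(C)=O)=C41)O2
F6 | step 14 | 10-O-trimethylsilyl ether of 25 | C=C(C)C(=O)O[C@H]1C[C@@](C)(O[Si](C)(C)C)[C@@H]2CC[C@](C)(CC3(O)OC(=O)C(COC(C)=O)=C31)O2
F7 | step 14 | 6-O-methanesulfonate of F6 | C=C(C)C(=O)O[C@H]1C[C@@](C)(O[Si](C)(C)C)[C@@H]2CC[C@](C)(CC3(OS(C)(=O)=O)OC(=O)C(COC(C)=O)=C31)O2
F8 | step 14 | 10-O-trimethylsilyl ether of 27 | C=C(C)C(=O)O[C@H]1C[C@@](C)(O[Si](C)(C)C)[C@@H]2CC[C@](C)(/C=C3/OC(=O)C(COC(C)=O)=C31)O2
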